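**Retrosynthetic overview**
1. Last cut: the ester C–O bond, giving the (1S,2R)-diol with a free primary hydroxyl and O-silylated (Z)-2-(hydroxymethyl)but-2-enoic acid. The acid comes from crotonaldehyde through (Z)-2-bromobut-2-enal and bromine–lithium exchange/CO2, which fixes the Z geometry.
2. The diol comes from an N-acyl oxazolidinone in which the CH2O carbon is at the carboxyl level; LiBH4 removes the auxiliary.
3. Enabling feature: the acyclic C1(OH)–C2–C3(O) unit next to one 3,4-dimethoxyphenyl ring, with the allylic CH2 on C2. With C3 as a carboxyl, C1–C2 is an aldol bond and the CH2 on C2 is the β-carbon of an acrylate, so the allylic CH2–CH= bond is a conjugate-addition bond.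
4. Key disconnections, made in one pot from three components: CH2–CH= (an (E)-styrenylborane from 4-ethynyl-1,2-dimethoxybenzene adds to N-acryloyl-(S)-4-benzyloxazolidinone) and C1–C2 (boron aldol addition to 3,4-dimethoxybenzaldehyde), setting both stereocentres.
5. Rings: none is formed; both arene rings are bought and the oxazolidinone ring is a recovered auxiliary.

Key step: step 2

Remark on the chemistry: the dicyclohexylboron enolate is assumed to react through the same non-chelated closed transition state as the dibutylboron enolates of the Evans aldol reaction; the (S)-auxiliary is chosen on that basis. The target is read as (2R,3S) in the propyl chain (syn aldol pattern) with a Z enoate (methyl cis to the ester carbonyl).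

**Route**

Step 1
Reactants: 1 (S)-4-benzyloxazolidin-2-one; 2 acryloyl chloride
Product: 4 (S)-3-acryloyl-4-benzyloxazolidin-2-one, via magnesium amide 3 (not isolated)
Conditions: MeMgBr, THF, 0 °C; then 2, −78 to 0 °C
Reagents that add atoms: none
Why: N-acylation of the bromomagnesium salt of the oxazolidinone by the acid chloride should give the acrylimide, the weakly basic magnesium amide at low temperature avoiding anionic polymerisation, and the auxiliary stereocentre is not touched.

Step 2
Reactants: 4 (S)-3-acryloyl-4-benzyloxazolidin-2-one; 5 4-ethynyl-1,2-dimethoxybenzene; 6 3,4-dimethoxybenzaldehyde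
Product: 10 (S)-4-benzyl-3-[(2S,3S)-3-(3,4-dimethoxyphenyl)-2-[(E)-3-(3,4-dimethoxyphenyl)prop-2-en-1-yl]-3-hydroxypropanoyl]oxazolidin-2-one, via alkenylborane 7 (not isolated), via boron enolate 8 (not isolated), via boron aldolate 9 (not isolated)
Conditions: Cy2BH (from BH3·SMe2, cyclohexene), 5, THF, 0 °C to rt; then 4, [Rh(OMe)(cod)]2 (3 mol%), toluene, 30 °C; then 6, −78 to 0 °C; then pH 7 buffer, MeOH, H2O2, 0 °C
Reagents that add atoms: none
Why: Proposed new method: syn-hydroboration of 5 gives the (E)-alkenylborane 7; a monovalent rhodium methoxide takes over the alkenyl group from boron, the alkenylrhodium inserts the terminal CH2 of the s-cis acrylimide 4 (this makes the allylic CH2–CH= bond with the E geometry retained) and a second molecule of 7 releases the oxa-π-allylrhodium as the dicyclohexylboron (Z)-enolate 8, which adds to aldehyde 6 through a closed Zimmerman–Traxler chair. The closest known reaction types are the rhodium-catalysed 1,4-addition of B-aryl-9-borabicyclo[3.3.1]nonanes to enones under aprotic conditions, which gives boron enolates that can be trapped by aldehydes, and the Evans dialkylboron aldol reaction of N-acyl oxazolidinones; the new element is the use of an alkenyldialkylborane with an N-acryloyl oxazolidinone, so that the conjugate addition itself delivers the Evans enolate. No ring is closed. Both new stereocentres arise in the aldol event: the (Z)-enolate, the only geometry free of allylic 1,3-strain with the oxazolidinone, gives the syn relationship, and the (S)-benzyl group of the non-chelated, dipole-opposed imide enolate blocks one face so that the (2S,3S) adduct should form. The step needs 1,4- over 1,2-addition, alkenyl over cyclohexyl transfer and aldol reaction through boron and not through rhodium; these should be secured by the unsubstituted, strongly electrophilic β-carbon of 4, by the faster transmetalation of the sp2 carbon, and by adding 6 only after 4 is consumed and at −78 °C.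

Step 3
Reactants: 10 (S)-4-benzyl-3-[(2S,3S)-3-(3,4-dimethoxyphenyl)-2-[(E)-3-(3,4-dimethoxyphenyl)prop-2-en-1-yl]-3-hydroxypropanoyl]oxazolidin-2-one
Product: 11 (1S,2R)-1-(3,4-dimethoxyphenyl)-2-[(E)-3-(3,4-dimethoxyphenyl)prop-2-en-1-yl]propane-1,3-diol
Conditions: LiBH4, H2O (1 equiv), Et2O/THF, 0 °C
Reagents that add atoms: none
Why: Reductive cleavage of the Evans imide by lithium-chelated hydride delivery to the exocyclic carbonyl should be faster at 0 °C than retro-aldol cleavage or enolisation, so both stereocentres are kept and auxiliary 1 is recovered.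

Step 4
Reactants: 12 (E)-but-2-enal (crotonaldehyde)
Product: 14 (Z)-2-bromobut-2-enal, via dibromide 13 (not isolated)
Conditions: Br2, CH2Cl2, 0 °C; then Et3N, 0 °C to rt
Reagents that add atoms: bromine, BrBr
Why: Bromine addition to the enal followed by amine-induced dehydrobromination at the acidic α-position should give the α-bromo enal in its more stable geometry, with methyl trans to the formyl group (Z).

Step 5
Reactants: 14 (Z)-2-bromobut-2-enal
Product: 15 (Z)-2-bromobut-2-en-1-ol
Conditions: NaBH4, MeOH, 0 °C
Reagents that add atoms: none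
Why: Borohydride 1,2-reduction of the aldehyde should leave the alkene geometry and the C–Br bond untouched.

Step 6
Reactants: 15 (Z)-2-bromobut-2-en-1-ol
Product: 16 tert-butyl{[(Z)-2-bromobut-2-en-1-yl]oxy}dimethylsilane
Conditions: TBSCl, imidazole, DMF, rt
Reagents that add atoms: tert-butyldimethylsilyl chloride (TBSCl), CC(C)(C)[Si](C)(C)Cl
Why: Standard silyl ether formation on a primary allylic alcohol with imidazole-activated silyl chloride.

Step 7
Reactants: 16 tert-butyl{[(Z)-2-bromobut-2-en-1-yl]oxy}dimethylsilane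
Product: 19 (Z)-2-{[(tert-butyldimethylsilyl)oxy]methyl}but-2-enoic acid, via alkenyllithium 17 (not isolated), via lithium carboxylate 18 (not isolated)
Conditions: t-BuLi (2.1 equiv), Et2O, −78 °C; then CO2, −78 °C to rt; then cold 1 M HCl
Reagents that add atoms: carbon dioxide, O=C=O
Why: Bromine–lithium exchange at −78 °C should give a configurationally stable alkenyllithium that is carboxylated with retention, so the carboxyl group ends cis to the methyl group (Z).

Step 8
Reactants: 11 (1S,2R)-1-(3,4-dimethoxyphenyl)-2-[(E)-3-(3,4-dimethoxyphenyl)prop-2-en-1-yl]propane-1,3-diol; 19 (Z)-2-{[(tert-butyldimethylsilyl)oxy]methyl}but-2-enoic acid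
Product: 21 (2R,3S)-3-(3,4-dimethoxyphenyl)-2-[(E)-3-(3,4-dimethoxyphenyl)prop-2-en-1-yl]-3-hydroxypropyl (Z)-2-{[(tert-butyldimethylsilyl)oxy]methyl}but-2-enoate, via mixed anhydride 20 (not isolated)
Conditions: 2,4,6-trichlorobenzoyl chloride, Et3N, THF, rt; then 11, DMAP, toluene, 0 °C
Reagents that add atoms: none
Why: Yamaguchi esterification through mixed anhydride 20 should transfer the enoyl group to the unhindered primary hydroxyl much faster than to the secondary benzylic one, and the low temperature should keep the Z geometry of the acid.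

Step 9
Reactants: 21 (2R,3S)-3-(3,4-dimethoxyphenyl)-2-[(E)-3-(3,4-dimethoxyphenyl)prop-2-en-1-yl]-3-hydroxypropyl (Z)-2-{[(tert-butyldimethylsilyl)oxy]methyl}but-2-enoate
Product: 22 (2R,3S)-3-(3,4-dimethoxyphenyl)-2-[(E)-3-(3,4-dimethoxyphenyl)prop-2-en-1-yl]-3-hydroxypropyl (Z)-2-(hydroxymethyl)but-2-enoate (CNP0417076.1)
Conditions: HF·pyridine, pyridine, THF, 0 °C to rt
Reagents that add atoms: none
Why: Fluoride-mediated desilylation under pyridine-buffered conditions should free the primary allylic alcohol without ionising the electron-rich benzylic alcohol, moving the acyl group or isomerising the enoate.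

**Compound list**
1 | (S)-4-benzyloxazolidin-2-one | O=C1N[C@@H](Cc2ccccc2)CO1 | starting material
2 | acryloyl chloride | C=CC(=O)Cl | starting material
3 | bromomagnesium salt of (S)-4-benzyloxazolidin-2-one (not isolated) | O=C1N([Mg]Br)[C@@H](Cc2ccccc2)CO1 | intermediate
4 | (S)-3-acryloyl-4-benzyloxazolidin-2-one | C=CC(=O)N1[C@@H](Cc2ccccc2)COC1=O | intermediate
5 | 4-ethynyl-1,2-dimethoxybenzene | C#Cc1ccc(OC)c(OC)c1 | starting material
6 | 3,4-dimethoxybenzaldehyde | O=Cc1ccc(OC)c(OC)c1 | starting material
7 | dicyclohexyl[(E)-2-(3,4-dimethoxyphenyl)ethenyl]borane (not isolated) | COc1ccc(/C=C/B(C2CCCCC2)C2CCCCC2)cc1OC | intermediate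
8 | (S)-4-benzyl-3-[(1Z,4E)-1-(dicyclohexylboryloxy)-5-(3,4-dimethoxyphenyl)penta-1,4-dien-1-yl]oxazolidin-2-one (not isolated) | COc1ccc(/C=C/C/C=C(\OB(C2CCCCC2)C2CCCCC2)N2[C@@H](Cc3ccccc3)COC2=O)cc1OC | intermediate
9 | O-dicyclohexylboryl aldolate of 10 (not isolated) | O=C([C@@H](C/C=C/c1ccc(OC)c(OC)c1)[C@H](OB(C1CCCCC1)C1CCCCC1)c1ccc(OC)c(OC)c1)N1[C@@H](Cc2ccccc2)COC1=O | intermediate
10 | (S)-4-benzyl-3-[(2S,3S)-3-(3,4-dimethoxyphenyl)-2-[(E)-3-(3,4-dimethoxyphenyl)prop-2-en-1-yl]-3-hydroxypropanoyl]oxazolidin-2-one | O=C([C@@H](C/C=C/c1ccc(OC)c(OC)c1)[C@H](O)c1ccc(OC)c(OC)c1)N1[C@@H](Cc2ccccc2)COC1=O | intermediate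
11 | (1S,2R)-1-(3,4-dimethoxyphenyl)-2-[(E)-3-(3,4-dimethoxyphenyl)prop-2-en-1-yl]propane-1,3-diol | OC[C@@H](C/C=C/c1ccc(OC)c(OC)c1)[C@H](O)c1ccc(OC)c(OC)c1 | intermediate
12 | (E)-but-2-enal (crotonaldehyde) | C/C=C/C=O | starting material
13 | 2,3-dibromobutanal (racemic, not isolated; both stereocentres are lost in the elimination) | CC(Br)C(Br)C=O | intermediate
14 | (Z)-2-bromobut-2-enal | C/C=C(/C=O)Br | intermediate
15 | (Z)-2-bromobut-2-en-1-ol | C/C=C(/CO)Br | intermediate
16 | tert-butyl{[(Z)-2-bromobut-2-en-1-yl]oxy}dimethylsilane | C/C=C(/CO[Si](C)(C)C(C)(C)C)Br | intermediate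
17 | (E)-(1-{[tert-butyl(dimethyl)silyl]oxy}but-2-en-2-yl)lithium, lithium cis to methyl (not isolated) | C/C=C(/CO[Si](C)(C)C(C)(C)C)[Li] | intermediate
18 | lithium (Z)-2-{[(tert-butyldimethylsilyl)oxy]methyl}but-2-enoate (not isolated) | C/C=C(/CO[Si](C)(C)C(C)(C)C)C(=O)[O-].[Li+] | intermediate
19 | (Z)-2-{[(tert-butyldimethylsilyl)oxy]methyl}but-2-enoic acid | C/C=C(/CO[Si](C)(C)C(C)(C)C)C(=O)O | intermediate
20 | (Z)-2-{[(tert-butyldimethylsilyl)oxy]methyl}but-2-enoic 2,4,6-trichlorobenzoic anhydride (not isolated) | C/C=C(/CO[Si](C)(C)C(C)(C)C)C(=O)OC(=O)c1c(Cl)cc(Cl)cc1Cl | intermediate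
21 | (2R,3S)-3-(3,4-dimethoxyphenyl)-2-[(E)-3-(3,4-dimethoxyphenyl)prop-2-en-1-yl]-3-hydroxypropyl (Z)-2-{[(tert-butyldimethylsilyl)oxy]methyl}but-2-enoate | C/C=C(/CO[Si](C)(C)C(C)(C)C)C(=O)OC[C@@H](C/C=C/c1ccc(OC)c(OC)c1)[C@H](O)c1ccc(OC)c(OC)c1 | intermediate
22 | (2R,3S)-3-(3,4-dimethoxyphenyl)-2-[(E)-3-(3,4-dimethoxyphenyl)prop-2-en-1-yl]-3-hydroxypropyl (Z)-2-(hydroxymethyl)but-2-enoate | C/C=C(/CO)C(=O)OC[C@@H](C/C=C/c1ccc(OC)c(OC)c1)[C@H](O)c1ccc(OC)c(OC)c1 | target

**Step count and risks**
Total steps: 9. Longest linear sequence: 6 steps (steps 4, 5, 6, 7, 8, 9 from crotonaldehyde 12); the core branch is steps 1, 2, 3, 8, 9.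

Steps most likely to fail:

Step 2. The relay from rhodium to boron may not take place cleanly. The enolate could then be lost by oligomerisation of the acrylimide, or it could react as a rhodium enolate with poor facial selectivity. The fallback separates the two bond formations and uses known reactions, setting out from alkyne 5 and acrylimide 4. Zirconium-catalysed hydroboration of 5 with pinacolborane (Cp2Zr(H)Cl cat., Et3N, 60 °C) should give 2-[(E)-2-(3,4-dimethoxyphenyl)ethenyl]-4,4,5,5-tetramethyl-1,3,2-dioxaborolane F1. Hayashi–Miyaura addition of F1 to 4 under protic conditions ([Rh(OH)(cod)]2, dioxane/H2O, 30 °C), where the rhodium enolate is simply protonated, should give (S)-4-benzyl-3-[(E)-5-(3,4-dimethoxyphenyl)pent-4-enoyl]oxazolidin-2-one F2, with the same CH2–CH= bond. The classical Evans aldol reaction of F2 (Bu2BOTf, iPr2NEt, CH2Cl2, −78 °C; then 6; H2O2 work-up) then sets both stereocentres and comes back to the route at 10.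

Step 8. The secondary hydroxyl may be acylated as well, or the Z geometry may erode by reversible conjugate addition of the nucleophilic catalyst to the activated acid. The fallback makes the ester bond from the other side, by O-alkylation of the carboxylate, so that the acid is never activated; it sets out from diol 11. Selective sulfonylation of the primary hydroxyl (TsCl, pyridine, CH2Cl2, 0 °C) should give (2R,3S)-3-(3,4-dimethoxyphenyl)-2-[(E)-3-(3,4-dimethoxyphenyl)prop-2-en-1-yl]-3-hydroxypropyl 4-methylbenzenesulfonate F3. SN2 displacement with the caesium salt of acid 19 (Cs2CO3, DMF, 40 °C) comes back to the route at 21.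

Step 7. The alkenyllithium may lose its geometry, be quenched by proton transfer, or suffer migration of silicon from oxygen to carbon before carboxylation. The fallback introduces the carboxyl carbon without an organolithium and sets out from bromide 16. Palladium-catalysed methoxycarbonylation (Pd(OAc)2, dppf, CO, MeOH, Et3N, DMF, 60 °C), which proceeds with retention of alkene geometry, should give methyl (Z)-2-{[(tert-butyldimethylsilyl)oxy]methyl}but-2-enoate F4. Neutral ester cleavage (Me3SnOH, 1,2-dichloroethane, 70 °C) comes back to the route at acid 19.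

**Further compounds**
F1 | step 2 | 2-[(E)-2-(3,4-dimethoxyphenyl)ethenyl]-4,4,5,5-tetramethyl-1,3,2-dioxaborolane | COc1ccc(/C=C/B2OC(C)(C)C(C)(C)O2)cc1OC
F2 | step 2 | (S)-4-benzyl-3-[(E)-5-(3,4-dimethoxyphenyl)pent-4-enoyl]oxazolidin-2-one | COc1ccc(/C=C/CCC(=O)N2[C@@H](Cc3ccccc3)COC2=O)cc1OC
F3 | step 8 | (2R,3S)-3-(3,4-dimethoxyphenyl)-2-[(E)-3-(3,4-dimethoxyphenyl)prop-2-en-1-yl]-3-hydroxypropyl 4-methylbenzenesulfonate | Cc1ccc(S(=O)(=O)OC[C@@H](C/C=C/c2ccc(OC)c(OC)c2)[C@H](O)c2ccc(OC)c(OC)c2)cc1
F4 | step 7 | methyl (Z)-2-{[(tert-butyldimethylsilyl)oxy]methyl}but-2-enoate | C/C=C(/CO[Si](C)(C)C(C)(C)C)C(=O)OC
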